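Starting material that enters a flask at 4.0 min cannot stand for the 5.0 min of the run, for it has 1.00 min left, so slow addition of it costs target, and two times say how much.

all flasks: free catalyst 25 mM

| flask | starting material | second substrate | remark | time |
|---|---|---|---|---|
| gamma | 0.50 M | 0.50 M | run made earlier |  |
| delta | 0.70 M | 0.50 M | run made earlier |  |
| alpha | 1.1 M | 0.50 M | run made earlier |  |
| alder | 0.50 M (in portions, 4, over 4.0 min) | 0.500 M | first portion at the start, last at 4.0 min | 5.0 min |
| cedar | 0.50 M | 0.500 M (fed, over 4.0 min) | all else is in the flask from the start; the feed brings no volume worth counting | 5.0 min |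
| ash | 0.50 M | 0.500 M | everything together at the start | 5.0 min |
| oak | 0.50 M (fed, over 1.0 min) | 0.500 M | all else is in the flask from the start; the feed brings no volume worth counting | 5.0 min |
| larch | 0.50 M (fed, over 4.0 min) | 0.500 M | all else is in the flask from the start; the feed brings no volume worth counting | 5.0 min |

- gamma (time / min: target / %, starting material / %): 0.667: 12.2, 87.5; 1.33: 23.6, 76.7; 2.00: 32.9, 65.8; 3.00: 45.3, 54.8; 4.00: 53.8, 45.2; 5.00: 62.2, 37.2
- delta (time / min: target / %, starting material / %): 0.500: 9.1, 90.6; 1.00: 17.0, 82.4; 1.50: 24.1, 75.6; 2.50: 36.6, 62.1; 3.00: 42.3, 56.7; 4.00: 52.7, 48.5
- alpha (time / min: target / %, starting material / %): 0.500: 7.9, 91.2; 1.00: 15.7, 83.9; 1.50: 21.8, 77.5; 2.50: 33.1, 65.1; 3.00: 39.8, 60.5; 4.00: 47.6, 51.4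

(standard deviation of a reading: 0.5 percentage points)

* the flask with the highest amount of target, in percent of the starting material charged ("all alike" if they lie within 1.5 percentage points) (alder / cedar / ash / oak / larch / all alike)
* final target, as a percentage of the starting material charged, in alder
* final target, as a percentage of the starting material charged, in cedar
* final target, as a percentage of the starting material charged, in ash
* final target, as a percentage of the starting material charged, in oak
* final target, as a percentage of the starting material charged, in larch

- a reading or a percentage of target counts all its forms, free or not

At 4.00 min the gamma run holds 45.2% of its starting material and the alpha run 51.4%, although alpha was charged with twice as much, so the loss is close to first order (pseudo-first-order). The gamma reading of 37.2% at 5.00 min then gives a lifetime of 5.06 min, the time in which c(starting material) falls by the factor e. The other time is the dosing time, and their ratio is 0.791 for the slow feed. Each slice of a steady feed ages from its own entry, so summing the slices is the area under one exponential: at the end of the feed the fraction left is one minus exp(−ratio), divided by the ratio, and it then decays for the remaining time. This reckoning gives larch 43.3% of target, oak 58.9%, alder, summed portion by portion, 42.3%, and ash 62.8%, the highest of these. It gives no figure for cedar, whose second substrate is fed, for the lifetime was read in the gamma run with 0.50 M of second substrate present from the start.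

The forecast names ash, with alder 44%, cedar 61.5%, ash 62.3%, oak 59.3% and larch 45%, and treats second substrate as “effectively zero order, though its order was never varied directly”. Its figures, from its own rate constant, differ slightly from those above.

The flasks give alder 43.2%, cedar 66.1%, ash 62.0%, oak 58.4% and larch 44.1%, so cedar holds the most.

    starting material + free catalyst ⇌ catalyst intermediate A (K = 5.50 L mol⁻¹, k = 0.260 L mol⁻¹ s⁻¹)
    catalyst intermediate A ⇌ free catalyst + target (K = 5.10 M, k = 0.430 s⁻¹)
    second substrate + free catalyst ⇌ catalyst intermediate B (K = 1.10 L mol⁻¹, k = 0.220 L mol⁻¹ s⁻¹)
    catalyst intermediate B → free catalyst + second product (k = 0.0270 s⁻¹)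
    free catalyst + target ⇌ idle complex (K = 0.700 L mol⁻¹, k = 0.0190 L mol⁻¹ s⁻¹)

Cedar stands 4.1 percentage points above ash, with 34% of its starting material left at 5.00 min against 38% in ash. The lifetime read from gamma carries alder onward: left until 12 min, alder starts that stretch from 56% of starting material at 5.00 min, and the further 7.00 min should leave a quarter of it, 14.0% of the charge. At that time alder holds 15.9% of starting material and 83.8% of target.

The numbers in the tables stem from a simulated flask with constants of no real substance; noise was put on by code.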